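Start from the product G: in the readings it trails X, and you want the ratio of X to G early and late in a flask charged with 20 mM of J.

| setting | Thursday's | Sunday's | flask |
|---|---|---|---|
| J | 10 mM | 15 mM | 20 mM |
| remark | run made earlier | run made earlier |  |
| time |  |  | 80 min |

- Thursday's (time / min: X / %, G / %, J / %): 3.00: 1.6, 0, 98.0; 10.0: 6.7, 0.9, 92.5; 15.0: 11.0, 0.4, 89.7; 25.0: 14.8, 1.8, 84.9; 40.0: 19.2, 2.2, 78.6; 50.0: 21.3, 2.6, 74.7
- Sunday's (time / min: X / %, G / %, J / %): 8.00: 5.3, 0, 94.4; 15.0: 9.8, 0, 89.9; 25.0: 15.0, 2.4, 84.2; 30.0: 16.7, 1.4, 82.2; 40.0: 18.9, 2.7, 78.2; 50.0: 22.0, 3.5, 75.2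

(each reading ± 0.5 percentage points)

- ratio of X to G at 1.5 min
- ratio of X to G at 80 min

- steps under discussion: J <-> X; X <-> G; G <-> D

Does the charge matter? At 50.0 min, Thursday's run (10 mM) keeps 74.7 % of its J and Sunday's run (15 mM) keeps 75.2 %, a gap of 0.5 percentage points against a scatter of 0.5 points. So you carry fractions of the charge over to the flask, assuming the overlay holds at its charge.

How does G follow X? The readings themselves show no lag: Thursday's ratio of X to G reads 7.44 at 10.0 min and 8.19 at 50.0 min. But the steps under discussion put X between J and G, so you assume that G is made from X and should start with a lag. If X grows with time and G with its square, then time multiplied by the ratio of X to G stays constant. Pooling both runs at 50.0 min gives 355 min for this lag constant, a reading good to about 11.6 %.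

Your reckoning gives 237 at 1.5 min and 4.44 at 80 min. Expect a little less at the late time, since Thursday's X has already bent, growing 1.44-fold from 25.0 min to 50.0 min.

The forecast says 250 and 4.2, reasoning that “G is formed only through X”; its figures differ slightly from yours.

The flask gives 241 and 4.13.

    J ⇌ X (K = 0.497, k = 0.00849 min⁻¹)
    X ⇌ G (K = 1.61, k = 0.00551 min⁻¹)
    G ⇌ D (K = 25.3, k = 0.00473 min⁻¹)

Time multiplied by the ratio comes to 362 min early and 330 min late, against the lag constant of 355 min. At 80.0 min, G is still made 4.12 times faster than it is used up, and it stands at 5.90 %. With 12 mM of J, the lag constant again gives 237 and 4.44, since it is read in fractions of the charge; the computed ratios there are 241 and 4.13.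

(The numbers in the tables come from a simulation from invented constants, and the scatter is random.)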